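**Plan**
- Retrosynthesis: ring A is cut at C1–C2 and C2–C3. C2 and its bromine leave as dibromocarbene, which leaves the five-membered siloxydiene 11 (future C1, C3, C4, C5, C6).
- 11 is traced back through the C3–Br bond (bromination and silylation of enone 5), the C5–Br bond (vinylogous acid bromide) and the C6–O bond (carbenoid O–H insertion of 2-diazocyclopentane-1,3-dione into 2-bromophenol).
- Forward: the five-membered ring is bought as cyclopentane-1,3-dione, ring B is attached through oxygen, the two ring bromines are placed, and ring A arises last by one-carbon enlargement with aromatisation.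
- Enabling feature: in ring A the C1 hydroxyl sits between C2–Br and C6–OAr, C3 and C5 carry bromine, and C4 (para to the hydroxyl) carries hydrogen. Phenol bromination cannot leave C4 free, but a C–Br unit inserted between C1 and C3 of a cyclopentadiene with a C4 methylene gives exactly this array.
- Stereochemistry: the target is achiral, so nothing has to be set; the stereocentres of 7 and 12 are transient and racemic.

Key step: step 7

Remark on locants: C1–C6 always mean the ring A atoms of the target and ring B is the 2-bromophenyl ring; the five-membered compounds are named with their own IUPAC locants.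
Remark on the carbene source: the ring CH2 of 11 is a doubly allylic cyclopentadiene methylene and is assumed too acidic for bromoform/alkoxide conditions, so dibromocarbene is delivered base-free and cold from PhHgCBr3/NaI. Reagent 10 and its by-product are highly toxic organomercurials.

**Step 1**
Reactants: 1 cyclopentane-1,3-dione
Product: 2 2-diazocyclopentane-1,3-dione
Conditions: p-ABSA, Et3N, MeCN, 0 °C to rt
Reagents that add atoms: 4-acetamidobenzenesulfonyl azide (p-ABSA), CC(=O)Nc1ccc(cc1)S(=O)(=O)N=[N+]=[N-]
Why: Regitz diazo transfer, in which the amine-generated enolate of the acidic 1,3-dione attacks the terminal azide nitrogen and the triazene adduct fragments to the 2-diazo-1,3-dione and the sulfonamide.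

**Step 2**
Reactants: 2 2-diazocyclopentane-1,3-dione, 3 2-bromophenol
Product: 4 2-(2-bromophenoxy)-3-hydroxycyclopent-2-en-1-one (enol form of 2-(2-bromophenoxy)cyclopentane-1,3-dione)
Conditions: Rh2(OAc)4 (1 mol %), 3 (1.5 equiv), 1,2-dichloroethane, 60 °C, slow addition of 2
Reagents that add atoms: none
Why: Carbenoid O–H insertion, in which the electrophilic rhodium carbenoid of the acceptor/acceptor diazo compound is captured by the phenolic oxygen and the oxonium ylide shifts its proton to carbon, a path that for phenols should outrun attack on the ring carbons.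

**Step 3**
Reactants: 4 2-(2-bromophenoxy)-3-hydroxycyclopent-2-en-1-one
Product: 5 3-bromo-2-(2-bromophenoxy)cyclopent-2-en-1-one
Conditions: (COBr)2, DMF (cat.), CH2Cl2, 0 °C to rt
Reagents that add atoms: oxalyl bromide, BrC(=O)C(=O)Br
Why: Vinylogous acid to vinylogous acyl bromide conversion through Vilsmeier-type activation of the enol oxygen and addition–elimination by bromide, and because the 2-substituted dione is symmetric only one bromoenone can form.

**Step 4**
Reactants: 5 3-bromo-2-(2-bromophenoxy)cyclopent-2-en-1-one
Product: 7 3,5-dibromo-2-(2-bromophenoxy)cyclopent-2-en-1-one (racemic), via silyl dienol ether 6 (not isolated)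
Conditions: TBSOTf, iPr2NEt, CH2Cl2, −78 to −20 °C; then NBS, THF, −78 to 0 °C
Reagents that add atoms: tert-butyldimethylsilyl triflate (silyl group, present in 6 only), CC(C)(C)[Si](C)(C)OS(=O)(=O)C(F)(F)F; N-bromosuccinimide, O=C1CCC(=O)N1Br
Why: Soft enolisation of the cyclopentenone at the CH2 next to the carbonyl gives the cross-conjugated 2-siloxydiene, whose enol ether carbon is then brominated by NBS (silyl enol ether halogenation) while the electron-poor bromoenone double bond and ring B are left alone.

**Step 5**
Reactants: 8 chloro(phenyl)mercury (PhHgCl), 9 bromoform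
Product: 10 phenyl(tribromomethyl)mercury (PhHgCBr3)
Conditions: KOtBu, benzene, 0–5 °C
Reagents that add atoms: none
Why: Seyferth reagent preparation, in which the tribromomethyl anion formed from bromoform and KOtBu substitutes chloride at mercury in the cold faster than it loses bromide, giving a storable base-free dibromocarbene donor.

**Step 6**
Reactants: 7 3,5-dibromo-2-(2-bromophenoxy)cyclopent-2-en-1-one
Product: 11 tert-butyl{[2,4-dibromo-5-(2-bromophenoxy)cyclopenta-1,4-dien-1-yl]oxy}dimethylsilane
Conditions: TBSOTf, iPr2NEt, CH2Cl2, −78 °C; cold pentane extraction, used at once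
Reagents that add atoms: tert-butyldimethylsilyl triflate, CC(C)(C)[Si](C)(C)OS(=O)(=O)C(F)(F)F
Why: Soft enolisation of an alpha-bromo ketone, in which O-silylation is followed by removal of the CHBr hydrogen, the most acidic one because it is flanked by the silyloxocarbenium carbon and bromine, to give the 2-bromo silyl enol ether with all four heteroatom substituents on sp2 carbons.

**Step 7**
Reactants: 11 tert-butyl{[2,4-dibromo-5-(2-bromophenoxy)cyclopenta-1,4-dien-1-yl]oxy}dimethylsilane, 10 phenyl(tribromomethyl)mercury
Product: 14 2,3,5-tribromo-6-(2-bromophenoxy)phenol, via dibromocyclopropane 12 (not isolated), via aryl silyl ether 13 (not isolated)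
Conditions: NaI, 2,6-di-tert-butyl-4-methylpyridine (DTBMP), DME, −15 to 0 °C; filtration; then TBAF, AcOH, THF, 0 °C
Reagents that add atoms: none
Why: Iodide displaces the tribromomethyl anion from mercury, the anion loses bromide to free dibromocarbene without any strong base, and the electrophilic carbene adds in a concerted cheletropic (2+1) step to the siloxy-bearing double bond of 11 (future C1 and C3) to give cyclopropane 12. The siloxy lone pair then drives disrotatory two-electron opening of the cyclopropane with loss of the endo bromide, which breaks the old C1–C3 bond, makes the carbene carbon C2 with its remaining bromine, and gives a cation that is the C4-protonated arenium ion of silyl ether 13; loss of the C4 proton to the hindered pyridine aromatises ring A irreversibly, and buffered fluoride frees the phenol. The closest known reaction type is the dihalocarbene ring expansion of cyclic silyl enol ethers to 2-halo enones and of siloxyindenes to 2-halo-1-naphthols. Ring A is not closed by a cyclisation: the five-membered carbocycle grows by one carbon through cyclopropanation and electrocyclic opening, so that C1–C2 and C2–C3 are the two new ring bonds. No stereocentre remains, since 12 is a racemic, necessarily cis-fused intermediate. The step needs site selectivity for the siloxy over the aryloxy double bond, which the stronger donor ability of the silyl enol ether oxygen should provide (the aryloxy lone pair is shared with ring B), and the cold, base-free conditions keep the acidic C4 methylene of 11 from being deprotonated or shifted.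

**Compound list**
1 | cyclopentane-1,3-dione | O=C1CCC(=O)C1 | starting material
2 | 2-diazocyclopentane-1,3-dione | [N-]=[N+]=C1C(=O)CCC1=O | intermediate
3 | 2-bromophenol | Oc1ccccc1Br | starting material
4 | 2-(2-bromophenoxy)-3-hydroxycyclopent-2-en-1-one (drawn as enol) | O=C1CCC(O)=C1Oc1ccccc1Br | intermediate
5 | 3-bromo-2-(2-bromophenoxy)cyclopent-2-en-1-one | O=C1CCC(Br)=C1Oc1ccccc1Br | intermediate
6 | tert-butyl{[4-bromo-5-(2-bromophenoxy)cyclopenta-1,4-dien-1-yl]oxy}dimethylsilane | CC(C)(C)[Si](C)(C)OC1=CCC(Br)=C1Oc1ccccc1Br | intermediate
7 | 3,5-dibromo-2-(2-bromophenoxy)cyclopent-2-en-1-one (racemic) | O=C1C(Br)CC(Br)=C1Oc1ccccc1Br | intermediate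
8 | chloro(phenyl)mercury (PhHgCl) | Cl[Hg]c1ccccc1 | starting material
9 | bromoform | BrC(Br)Br | starting material
10 | phenyl(tribromomethyl)mercury (PhHgCBr3) | BrC(Br)(Br)[Hg]c1ccccc1 | intermediate
11 | tert-butyl{[2,4-dibromo-5-(2-bromophenoxy)cyclopenta-1,4-dien-1-yl]oxy}dimethylsilane | CC(C)(C)[Si](C)(C)OC1=C(Br)CC(Br)=C1Oc1ccccc1Br | intermediate
12 | tert-butyl{[3,5,6,6-tetrabromo-2-(2-bromophenoxy)bicyclo[3.1.0]hex-2-en-1-yl]oxy}dimethylsilane (racemic, cis-fused) | CC(C)(C)[Si](C)(C)OC12C(Oc3ccccc3Br)=C(Br)CC1(Br)C2(Br)Br | intermediate
13 | tert-butyl[2,3,5-tribromo-6-(2-bromophenoxy)phenoxy]dimethylsilane | CC(C)(C)[Si](C)(C)Oc1c(Br)c(Br)cc(Br)c1Oc1ccccc1Br | intermediate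
14 | 2,3,5-tribromo-6-(2-bromophenoxy)phenol | Oc1c(Br)c(Br)cc(Br)c1Oc1ccccc1Br | target

Total steps: 7. Longest linear sequence: 6 (steps 1, 2, 3, 4, 6, 7).

**Steps most likely to fail**

1. Step 7. Carbene transfer to the fully substituted, bromine-bearing siloxy double bond may be slow enough that addition at the aryloxy double bond or a hydrogen shift in the diene competes, which would give constitutional isomers of ring A.
Fallback: the C3 bromine is taken out of the carbene step. The route is left at silyl dienol ether 6, which is extracted cold into pentane instead of being brominated. Its siloxy double bond is only trisubstituted and carries no bromine, so the same transfer (10, NaI, DTBMP, DME, −15 °C) should take place there. It would lead through tert-butyl{[3,6,6-tribromo-2-(2-bromophenoxy)bicyclo[3.1.0]hex-2-en-1-yl]oxy}dimethylsilane F1 and tert-butyl[3,6-dibromo-2-(2-bromophenoxy)phenoxy]dimethylsilane F2 and, after TBAF/AcOH, give 3,6-dibromo-2-(2-bromophenoxy)phenol F3, which lacks only the C3 bromine. That bromine would then be directed by a temporary C4 amino group. Nitration para to the hydroxyl (HNO3, AcOH, 0 °C) would give 3,6-dibromo-2-(2-bromophenoxy)-4-nitrophenol F4. Reduction (Fe powder, NH4Cl, EtOH/H2O) would give 4-amino-3,6-dibromo-2-(2-bromophenoxy)phenol F5. Bromination at the only free position ortho to nitrogen (NBS, MeCN, −10 °C) would give 4-amino-2,3,5-tribromo-6-(2-bromophenoxy)phenol F6. Hydrodediazoniation (NaNO2, H2SO4, then H3PO2) would return to the route at 14.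

2. Step 6. The amine may remove a hydrogen of the ring CH2 instead of the CHBr hydrogen, or trigger loss of HBr towards a cyclopentadienone, and the diene may isomerise or dimerise while being handled.
Fallback: the enolate position is fixed reductively, without any amine. From 7, acid-mediated enol bromination (pyridinium tribromide, AcOH, rt) would give 3,5,5-tribromo-2-(2-bromophenoxy)cyclopent-2-en-1-one F7. Zinc dust (THF, −20 °C) would then remove one geminal bromine as a Reformatsky-type zinc bromoenolate, and O-silylation with TBSOTf would return to the route at 11.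

3. Step 2. The rhodium carbenoid may attack a ring carbon of the phenol or the enol oxygen of the product instead of the phenolic O–H, or the diazo compound may decompose by ring contraction.
Fallback: the C–O bond is made by umpolung at trivalent iodine instead of through a metal carbenoid. From 1, PhI(OAc)2 and Na2CO3 in MeOH at 0 °C would give the iodonium ylide 3-oxo-2-(phenyliodonio)cyclopent-1-en-1-olate F8. On warming with 3 in MeCN the ylide would be protonated by the phenol and collapse by ligand coupling at iodine, returning to the route at 4.

**Further compounds**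
F1 | step 7 | tert-butyl{[3,6,6-tribromo-2-(2-bromophenoxy)bicyclo[3.1.0]hex-2-en-1-yl]oxy}dimethylsilane (racemic, cis-fused) | CC(C)(C)[Si](C)(C)OC12C(Oc3ccccc3Br)=C(Br)CC1C2(Br)Br
F2 | step 7 | tert-butyl[3,6-dibromo-2-(2-bromophenoxy)phenoxy]dimethylsilane | CC(C)(C)[Si](C)(C)Oc1c(Br)ccc(Br)c1Oc1ccccc1Br
F3 | step 7 | 3,6-dibromo-2-(2-bromophenoxy)phenol | Oc1c(Br)ccc(Br)c1Oc1ccccc1Br
F4 | step 7 | 3,6-dibromo-2-(2-bromophenoxy)-4-nitrophenol | Oc1c(Br)cc([N+](=O)[O-])c(Br)c1Oc1ccccc1Br
F5 | step 7 | 4-amino-3,6-dibromo-2-(2-bromophenoxy)phenol | Nc1cc(Br)c(O)c(Oc2ccccc2Br)c1Br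
F6 | step 7 | 4-amino-2,3,5-tribromo-6-(2-bromophenoxy)phenol | Nc1c(Br)c(Br)c(O)c(Oc2ccccc2Br)c1Br
F7 | step 6 | 3,5,5-tribromo-2-(2-bromophenoxy)cyclopent-2-en-1-one | O=C1C(Br)(Br)CC(Br)=C1Oc1ccccc1Br
F8 | step 2 | 3-oxo-2-(phenyliodonio)cyclopent-1-en-1-olate | [O-]C1=C([I+]c2ccccc2)C(=O)CC1
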